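**Spent share.** I began from one ratio: conversion plus double product, over the equivalents of reagent charged. Each mono adduct and over-reaction product holds one reagent and each double product two, so the ratio is the share of the charge consumed. On the mean readings of the west run, this spent share stood at 0.999, which made the reagent the limiting reagent there.

| flask | substrate | reagent | remark | time |
|---|---|---|---|---|
| east | 20 mM | 0.75 equiv | run made earlier |  |
| south-west | 20 mM | 1.1 equiv | run made earlier |  |
| west | 40 mM | 1.5 equiv | run made earlier |  |
| flask | 20 mM | 1.50 equiv |  | 30 h |

- east (time / h: substrate / %, double product / %, single product / %): 3.00: 41, 17, 1; 6.00: 42, 14, 0; 10.0: 42, 16, 0; 15.0: 40, 14, 0; 20.0: 43, 16, 0; 25.0: 41, 17, 0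
- south-west (time / h: substrate / %, double product / %, single product / %): 3.00: 25, 33, 4; 6.00: 23, 33, 0; 10.0: 24, 32, 0; 15.0: 26, 33, 0; 20.0: 25, 34, 0; 25.0: 23, 31, 0
- west (time / h: substrate / %, double product / %, single product / %): 5.00: 8, 58, 1; 10.0: 10, 56, 0; 15.0: 9, 59, 2; 20.0: 5, 59, 0; 25.0: 11, 60, 3

(scatter of a reading: 1.5 percentage points)

- for single product the crystals are counted in
- as a solid, counted per litre of solution: crystals
- reactions considered so far: single product -> over-reaction product; substrate + reagent -> single product; reagent + other mono adduct -> double product; reagent + single product -> double product; crystals <-> single product; substrate + reagent -> other mono adduct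
- the reaction counts as stopped when no species that holds the substrate changes by six tenths of a point or more over the second half of the time

1. at 30 h, what has stopped the reaction, if anything has (the reagent has run out first / all of the substrate has reacted / forward and back rates have come level / it is still moving)
2. how much of the substrate has reacted by 30 h
3. how much double product there is at 30 h, in percent of the substrate charged

**Time ladder.** In the south-west run, at the substrate concentration of the flask, substrate read 25 % at 3.00 h and 23 % at 25.0 h, so within the scatter its consumption had ended by the first reading. Single product went next, from 4 % at that reading to 0 % at 6.00 h. After that, the readings of that run showed no trend beyond the scatter of 1.5 percentage points. The asked time is ten times that first reading, so I expected the flask to be governed by its charge, no longer by its rates.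

**My reckoning.** The west run has the equivalents of the flask at twice the concentration, and I assumed that dilution left the split unchanged. Its mean substrate of 8.60 % gave me 91.4 % reacted in the flask, and the spent share then gave 58.4 % double product.

**The forecast.** The forecast said that by the asked time the reagent has run out first, with 91.5 % reacted and 58.5 % double product, close to my figures, and held that “the flask should resemble the west run”.

**The flask.** In the flask, the reagent has run out first, with 91.2 % reacted, 58.8 % double product, a spent share of 1.00 and 0 % of its reagent left.

    single product → over-reaction product (k = 1.70 × 10⁻⁴ s⁻¹)
    substrate + reagent → single product (k = 0.0440 M⁻¹ s⁻¹)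
    reagent + other mono adduct → double product (k = 0.0950 M⁻¹ s⁻¹)
    reagent + single product → double product (k = 0.0890 M⁻¹ s⁻¹)
    crystals ⇌ single product, rate k5*(cs5 - [single product]) while solid is left; crystals form when [single product] > cs5 (solubility = 13.0 mM, k = 0.00320 s⁻¹)
    substrate + reagent → other mono adduct (k = 0.0840 M⁻¹ s⁻¹)

In the flask, the half-life of the reagent by the path to other mono adduct was 0.21 h at 0.0555 h, far shorter than the 30 h asked. The neighbour charged with 6.00 equiv reached a spent share of 0.332, and 67 % of its own reagent charge stood unused.

(The earlier runs and the new flask were computed with constants of no real substance; scatter was added.)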